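**Retrosynthetic overview**

1. The target is reached by global hydrogenolysis of its tetra-O-benzyl ether. Rings A and B are bought as benzaldehydes; ring C (the 4-pyranone) is the only ring built, and it is built last.
2. Ring C is opened at C4–C4a: the carboxyl of a 3-aryloxy-2-benzyloxy-3-arylacrylic acid, already tied to ring A through O1, acylates the arene. The plan rests on C4a of ring A, the only unsubstituted carbon ortho to O1 (C8 carries a methoxyl), which is also ortho to the C5 oxygen and para to the C7 methoxyl.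
3. The acrylic acid comes from its ethyl ester, made by vinyl C–O1 coupling of 5-benzyloxy-2,3-dimethoxyphenol with the enol triflate of an α-benzyloxy β-keto ester. The keto ester comes from aldol addition of ethyl (benzyloxy)acetate to the ring B aldehyde, then oxidation.
4. The ring A phenol comes from 3-hydroxy-4,5-dimethoxybenzaldehyde (MOM on, Baeyer–Villiger, benzylation, MOM off). The ring B aldehyde comes from 2,4-dihydroxybenzaldehyde (benzylation, Baeyer–Villiger, methylation, Vilsmeier–Haack formylation).

Key step: step 14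

Remark: the aldol adduct is carried as a racemic diastereomer mixture because both stereocentres are destroyed later; the enol triflate and the enol ethers are drawn with the geometry expected from the chelated sodium enolate, and the other alkene isomer should also serve since acid equilibrates this push–pull alkene.

**Route**

Step 1
Reactants: 1 3-hydroxy-4,5-dimethoxybenzaldehyde
Product: 2 3,4-dimethoxy-5-(methoxymethoxy)benzaldehyde
Conditions: MOMCl, iPr2NEt, CH2Cl2, 0 °C to rt
Reagents that add atoms: chloromethyl methyl ether (MOMCl), COCCl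
Why: Williamson-type O-alkylation of the phenol gives an acetal that masks the future O1 through the peracid, carbonate and benzylation steps and can later be removed by mild acid without touching a benzyl ether.

Step 2
Reactants: 2 3,4-dimethoxy-5-(methoxymethoxy)benzaldehyde
Product: 4 3,4-dimethoxy-5-(methoxymethoxy)phenol, via aryl formate 3 (not isolated)
Conditions: mCPBA, CH2Cl2, 0 °C to rt; aq NaHCO3 wash; then K2CO3 (cat.), MeOH, rt
Reagents that add atoms: mCPBA, OOC(=O)c1cccc(Cl)c1
Why: Baeyer–Villiger oxidation in which the electron-rich aryl group (para-methoxyl) migrates in preference to hydride to give the formate, which methanolysis cleaves to the phenol.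

Step 3
Reactants: 4 3,4-dimethoxy-5-(methoxymethoxy)phenol
Product: 5 5-(benzyloxy)-1,2-dimethoxy-3-(methoxymethoxy)benzene
Conditions: BnBr, K2CO3, DMF, rt
Reagents that add atoms: benzyl bromide, BrCc1ccccc1
Why: Williamson etherification of the only free phenol installs the benzyl group on the oxygen that becomes the C5 oxygen of the flavone.

Step 4
Reactants: 5 5-(benzyloxy)-1,2-dimethoxy-3-(methoxymethoxy)benzene
Product: 6 5-(benzyloxy)-2,3-dimethoxyphenol
Conditions: HCl (cat.), MeOH, 50 °C
Reagents that add atoms: none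
Why: Acid-catalysed acetal exchange with methanol removes the MOM group selectively, since benzyl and methyl aryl ethers are inert to dilute methanolic acid.

Step 5
Reactants: 7 2,4-dihydroxybenzaldehyde
Product: 8 2,4-bis(benzyloxy)benzaldehyde
Conditions: BnBr (2.2 equiv), K2CO3, DMF, 60 °C
Reagents that add atoms: benzyl bromide, BrCc1ccccc1
Why: Double Williamson etherification, with gentle heating to alkylate the hydrogen-bonded 2-hydroxyl as well.

Step 6
Reactants: 8 2,4-bis(benzyloxy)benzaldehyde
Product: 10 2,4-bis(benzyloxy)phenol, via aryl formate 9 (not isolated)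
Conditions: mCPBA, CH2Cl2, 0 °C to rt; aq NaHCO3 wash; then K2CO3 (cat.), MeOH, rt
Reagents that add atoms: mCPBA, OOC(=O)c1cccc(Cl)c1
Why: Baeyer–Villiger oxidation of an ortho,para-dialkoxybenzaldehyde, where aryl migration is strongly favoured, followed by methanolysis of the formate.

Step 7
Reactants: 10 2,4-bis(benzyloxy)phenol
Product: 11 2,4-bis(benzyloxy)-1-methoxybenzene
Conditions: MeI, K2CO3, acetone, reflux
Reagents that add atoms: iodomethane, CI
Why: Williamson O-methylation of the phenol sets the methoxyl that becomes the 5′-methoxyl of ring B.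

Step 8
Reactants: 11 2,4-bis(benzyloxy)-1-methoxybenzene
Product: 13 2,4-bis(benzyloxy)-5-methoxybenzaldehyde, via iminium chloride 12 (not isolated)
Conditions: POCl3, DMF, 0 to 70 °C; then aq NaOAc
Reagents that add atoms: N,N-dimethylformamide, CN(C)C=O; water, O
Why: Vilsmeier–Haack formylation should go to the carbon ortho to one benzyloxy group and para to the other, as with other 1,2,4-trialkoxybenzenes, because the carbon between the two benzyloxy groups is hindered and the remaining carbon is activated by one methoxyl only.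

Step 9
Reactants: 14 ethyl (benzyloxy)acetate; 13 2,4-bis(benzyloxy)-5-methoxybenzaldehyde
Product: 16 ethyl 2-(benzyloxy)-3-[2,4-bis(benzyloxy)-5-methoxyphenyl]-3-hydroxypropanoate (racemic mixture of diastereomers), via lithium enolate 15 (not isolated)
Conditions: LiN(iPr)2, THF, −78 °C; then 13, −78 °C; AcOH quench
Reagents that add atoms: none
Why: Crossed aldol addition of a preformed lithium glycolate enolate to a non-enolisable aldehyde; the two new stereocentres are formed without control and are removed in steps 10 and 11.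

Step 10
Reactants: 16 ethyl 2-(benzyloxy)-3-[2,4-bis(benzyloxy)-5-methoxyphenyl]-3-hydroxypropanoate
Product: 17 ethyl 2-(benzyloxy)-3-[2,4-bis(benzyloxy)-5-methoxyphenyl]-3-oxopropanoate (racemic)
Conditions: Dess–Martin periodinane, CH2Cl2, rt
Reagents that add atoms: none
Why: Dess–Martin oxidation of a secondary benzylic alcohol to the ketone under near-neutral conditions that leave benzyl ethers and the ester untouched.

Step 11
Reactants: 17 ethyl 2-(benzyloxy)-3-[2,4-bis(benzyloxy)-5-methoxyphenyl]-3-oxopropanoate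
Product: 19 ethyl (E)-2-(benzyloxy)-3-[2,4-bis(benzyloxy)-5-methoxyphenyl]-3-{[(trifluoromethyl)sulfonyl]oxy}prop-2-enoate (triflate cis to the ester), via sodium enolate 18 (not isolated)
Conditions: NaH, Et2O, 0 °C; then Tf2O, −78 to 0 °C
Reagents that add atoms: trifluoromethanesulfonic anhydride, O=S(=O)(OS(=O)(=O)C(F)(F)F)C(F)(F)F
Why: O-sulfonylation of a β-keto ester enolate by the hard electrophile Tf2O is a standard route to β-triflyloxy enoates, and chelation of sodium between the enolate and ester oxygens should place the triflate cis to the ester.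

Step 12
Reactants: 19 ethyl (E)-2-(benzyloxy)-3-[2,4-bis(benzyloxy)-5-methoxyphenyl]-3-{[(trifluoromethyl)sulfonyl]oxy}prop-2-enoate; 6 5-(benzyloxy)-2,3-dimethoxyphenol
Product: 20 ethyl (E)-2-(benzyloxy)-3-[5-(benzyloxy)-2,3-dimethoxyphenoxy]-3-[2,4-bis(benzyloxy)-5-methoxyphenyl]prop-2-enoate (aryloxy group cis to the ester)
Conditions: Pd2(dba)3 (2.5 mol%), tBuXPhos (6 mol%), K3PO4, toluene, 80 °C
Reagents that add atoms: none
Why: Palladium-catalysed C–O cross-coupling (Buchwald–Hartwig-type etherification) of a vinyl triflate with a phenol: the electron-poor β-triflyloxy enoate adds readily to zerovalent palladium, the bulky biaryl phosphine drives C–O reductive elimination with retention of alkene geometry, the weak insoluble base keeps free phenoxide low so that attack at sulfur is suppressed, and any uncatalysed addition–elimination at the β-carbon leads to the same product.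

Step 13
Reactants: 20 ethyl (E)-2-(benzyloxy)-3-[5-(benzyloxy)-2,3-dimethoxyphenoxy]-3-[2,4-bis(benzyloxy)-5-methoxyphenyl]prop-2-enoate
Product: 21 (E)-2-(benzyloxy)-3-[5-(benzyloxy)-2,3-dimethoxyphenoxy]-3-[2,4-bis(benzyloxy)-5-methoxyphenyl]prop-2-enoic acid
Conditions: LiOH, THF–H2O, 50 °C; then aq HCl to pH 3, 0 °C
Reagents that add atoms: lithium hydroxide, [Li+].[OH-]
Why: Saponification of the ethyl ester is the usual way to 3-aryloxyacrylic acids; the aryl vinyl ether and the benzyl ethers are base-stable, and the carboxylate, once formed, is shielded from conjugate attack.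

Step 14
Reactants: 21 (E)-2-(benzyloxy)-3-[5-(benzyloxy)-2,3-dimethoxyphenoxy]-3-[2,4-bis(benzyloxy)-5-methoxyphenyl]prop-2-enoic acid
Product: 23 3,5-bis(benzyloxy)-2-[2,4-bis(benzyloxy)-5-methoxyphenyl]-7,8-dimethoxy-4H-chromen-4-one, via mixed trifluoroacetic anhydride 22 (not isolated)
Conditions: (CF3CO)2O (3 equiv), CH2Cl2, 0 °C to rt
Reagents that add atoms: none
Why: Trifluoroacetic anhydride turns the acid into mixed anhydride 22, which ionises to an acylium ion stabilised by the vinylogous O1 lone pair; C4a of ring A attacks it and the arenium ion loses its proton to give the 4-pyranone (intramolecular Friedel–Crafts acylation). The closest known reactions are the ring closures of 3-aryloxyacrylic and 3-aryloxycinnamic acids to chromones and flavones and the anhydride-mediated cyclisations of aryloxy acids onto alkoxyarenes. Ring C closes in a six-membered mode, formally 6-exo-trig at the anhydride carbonyl, with the carboxyl and O1 held cis on the alkene. No stereocentre is formed. The step needs site selectivity on ring A and selectivity against ring B: O1 is already fixed at C8a and C8 carries a methoxyl, so C4a (ortho to the C5 benzyloxy, para to the C7 methoxyl) is the only carbon the tether can reach and the 5,6,7-isomer cannot form, while ring B could only close a five-membered indenone from the other alkene isomer at a carbon activated by a single methoxyl. The benzyl ethers should survive the trifluoroacetic acid set free at or below room temperature.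

Step 15
Reactants: 23 3,5-bis(benzyloxy)-2-[2,4-bis(benzyloxy)-5-methoxyphenyl]-7,8-dimethoxy-4H-chromen-4-one
Product: 24 3,5-dihydroxy-2-(2,4-dihydroxy-5-methoxyphenyl)-7,8-dimethoxy-4H-chromen-4-one (CNP0319239.0)
Conditions: H2 (1 atm), 10% Pd/C, THF–MeOH, rt
Reagents that add atoms: none
Why: Catalytic hydrogenolysis should cleave all four benzyl ethers, while the donor-substituted tetrasubstituted C2=C3 bond and the three methyl ethers are not touched under one atmosphere of hydrogen.

**Compound list**

1 | 3-hydroxy-4,5-dimethoxybenzaldehyde | COc1cc(C=O)cc(O)c1OC | starting material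
2 | 3,4-dimethoxy-5-(methoxymethoxy)benzaldehyde | COCOc1cc(C=O)cc(OC)c1OC | intermediate
3 | 3,4-dimethoxy-5-(methoxymethoxy)phenyl formate | COCOc1cc(OC=O)cc(OC)c1OC | intermediate (not isolated)
4 | 3,4-dimethoxy-5-(methoxymethoxy)phenol | COCOc1cc(O)cc(OC)c1OC | intermediate
5 | 5-(benzyloxy)-1,2-dimethoxy-3-(methoxymethoxy)benzene | COCOc1cc(OCc2ccccc2)cc(OC)c1OC | intermediate
6 | 5-(benzyloxy)-2,3-dimethoxyphenol | COc1cc(OCc2ccccc2)cc(O)c1OC | intermediate
7 | 2,4-dihydroxybenzaldehyde | O=Cc1ccc(O)cc1O | starting material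
8 | 2,4-bis(benzyloxy)benzaldehyde | O=Cc1ccc(OCc2ccccc2)cc1OCc1ccccc1 | intermediate
9 | 2,4-bis(benzyloxy)phenyl formate | O=COc1ccc(OCc2ccccc2)cc1OCc1ccccc1 | intermediate (not isolated)
10 | 2,4-bis(benzyloxy)phenol | Oc1ccc(OCc2ccccc2)cc1OCc1ccccc1 | intermediate
11 | 2,4-bis(benzyloxy)-1-methoxybenzene | COc1ccc(OCc2ccccc2)cc1OCc1ccccc1 | intermediate
12 | N-[2,4-bis(benzyloxy)-5-methoxybenzylidene]-N-methylmethanaminium chloride | C[N+](C)=Cc1cc(OC)c(OCc2ccccc2)cc1OCc1ccccc1.[Cl-] | intermediate (not isolated)
13 | 2,4-bis(benzyloxy)-5-methoxybenzaldehyde | COc1cc(C=O)c(OCc2ccccc2)cc1OCc1ccccc1 | intermediate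
14 | ethyl (benzyloxy)acetate | CCOC(=O)COCc1ccccc1 | starting material
15 | lithium enolate of ethyl (benzyloxy)acetate | [Li+].CCOC([O-])=COCc1ccccc1 | intermediate (not isolated)
16 | ethyl 2-(benzyloxy)-3-[2,4-bis(benzyloxy)-5-methoxyphenyl]-3-hydroxypropanoate (racemic diastereomer mixture) | CCOC(=O)C(OCc1ccccc1)C(O)c1cc(OC)c(OCc2ccccc2)cc1OCc1ccccc1 | intermediate
17 | ethyl 2-(benzyloxy)-3-[2,4-bis(benzyloxy)-5-methoxyphenyl]-3-oxopropanoate (racemic) | CCOC(=O)C(OCc1ccccc1)C(=O)c1cc(OC)c(OCc2ccccc2)cc1OCc1ccccc1 | intermediate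
18 | sodium enolate of 17 | [Na+].CCOC(=O)C(OCc1ccccc1)=C([O-])c1cc(OC)c(OCc2ccccc2)cc1OCc1ccccc1 | intermediate (not isolated)
19 | ethyl (E)-2-(benzyloxy)-3-[2,4-bis(benzyloxy)-5-methoxyphenyl]-3-{[(trifluoromethyl)sulfonyl]oxy}prop-2-enoate | CCOC(=O)/C(OCc1ccccc1)=C(\OS(=O)(=O)C(F)(F)F)c1cc(OC)c(OCc2ccccc2)cc1OCc1ccccc1 | intermediate
20 | ethyl (E)-2-(benzyloxy)-3-[5-(benzyloxy)-2,3-dimethoxyphenoxy]-3-[2,4-bis(benzyloxy)-5-methoxyphenyl]prop-2-enoate | CCOC(=O)/C(OCc1ccccc1)=C(\Oc1cc(OCc2ccccc2)cc(OC)c1OC)c1cc(OC)c(OCc2ccccc2)cc1OCc1ccccc1 | intermediate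
21 | (E)-2-(benzyloxy)-3-[5-(benzyloxy)-2,3-dimethoxyphenoxy]-3-[2,4-bis(benzyloxy)-5-methoxyphenyl]prop-2-enoic acid | O=C(O)/C(OCc1ccccc1)=C(\Oc1cc(OCc2ccccc2)cc(OC)c1OC)c1cc(OC)c(OCc2ccccc2)cc1OCc1ccccc1 | intermediate
22 | mixed anhydride of 21 with trifluoroacetic acid | O=C(OC(=O)C(F)(F)F)/C(OCc1ccccc1)=C(\Oc1cc(OCc2ccccc2)cc(OC)c1OC)c1cc(OC)c(OCc2ccccc2)cc1OCc1ccccc1 | intermediate (not isolated)
23 | 3,5-bis(benzyloxy)-2-[2,4-bis(benzyloxy)-5-methoxyphenyl]-7,8-dimethoxy-4H-chromen-4-one | COc1cc(-c2oc3c(OC)c(OC)cc(OCc4ccccc4)c3c(=O)c2OCc2ccccc2)c(OCc2ccccc2)cc1OCc1ccccc1 | intermediate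
24 | 3,5-dihydroxy-2-(2,4-dihydroxy-5-methoxyphenyl)-7,8-dimethoxy-4H-chromen-4-one | COc1cc(-c2oc3c(OC)c(OC)cc(O)c3c(=O)c2O)c(O)cc1O | target

**Step count**

Total: 15 steps. Longest linear sequence: 11 steps (steps 5 to 15, from 7). The ring A branch (steps 1 to 4) joins at step 12.

**Steps most likely to fail**

Step 12. The phenoxide may attack the sulfonyl sulfur (triflyl transfer, which returns the keto ester), or C–O reductive elimination may stall at the crowded tetrasubstituted vinylpalladium centre. The fallback sets out from 17 and avoids both the sulfonate and the metal. The Vilsmeier reagent ((COCl)2, DMF, CH2Cl2) should convert 17 into ethyl 2-(benzyloxy)-3-[2,4-bis(benzyloxy)-5-methoxyphenyl]-3-chloroprop-2-enoate F1. Its chloride has no second electrophilic site, so heating with 6 and Cs2CO3 in DMF at 80 °C (classical addition–elimination of a phenoxide on a β-chloro enoate) should give the enol ether, returning to the route at 20.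

Step 14. The closure may stall at the mixed anhydride because the acylium ion is stabilised by the push–pull alkene. Acid may strip benzyl groups, ring A may be trifluoroacetylated at C6, or, after alkene isomerisation, ring B or its 2′-benzyloxy oxygen may trap the acyl group. The fallback builds ring C at O1–C2 and fixes the acyl carbon on ring A by directed ortho-metalation. It sets out from 5 and 13.
- Lithiation of 5 (n-BuLi, THF, 0 °C) at the CH flanked by the MOM and benzyl ethers, then N-methoxy-N-methyl-2-(benzyloxy)acetamide, should give 2-(benzyloxy)-1-[6-(benzyloxy)-3,4-dimethoxy-2-(methoxymethoxy)phenyl]ethan-1-one F2.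
- HCl in MeOH should remove the MOM group to give 2-(benzyloxy)-1-[6-(benzyloxy)-2-hydroxy-3,4-dimethoxyphenyl]ethan-1-one F3.
- Pinnick oxidation of 13 (NaClO2, NaH2PO4, 2-methyl-2-butene) should give 2,4-bis(benzyloxy)-5-methoxybenzoic acid F4.
- Steglich esterification of F3 with F4 (EDC·HCl, DMAP) should give 3-(benzyloxy)-2-[(benzyloxy)acetyl]-5,6-dimethoxyphenyl 2,4-bis(benzyloxy)-5-methoxybenzoate F5.
- Baker–Venkataraman rearrangement (LiN(SiMe3)2, THF) should give 2-(benzyloxy)-1-[6-(benzyloxy)-2-hydroxy-3,4-dimethoxyphenyl]-3-[2,4-bis(benzyloxy)-5-methoxyphenyl]propane-1,3-dione F6.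
- Cyclodehydration (p-TsOH, toluene, 80 °C) closes the pyranone, returning to the route at 23.

Step 15. The hindered 3-O-benzyl group may be removed incompletely, C2=C3 may be partly saturated on long exposure, or the hydroxyquinol-type ring B may oxidise in air during work-up. The fallback sets out from 23 and uses no hydrogen and no metal surface: BCl3 with pentamethylbenzene as benzyl-cation scavenger in CH2Cl2 at −78 °C, quenched with MeOH. None of the methoxyls is ortho or peri to the carbonyl, so they should survive; this returns to the route at 24.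

**Further compounds**

F1 | step 12 | ethyl 2-(benzyloxy)-3-[2,4-bis(benzyloxy)-5-methoxyphenyl]-3-chloroprop-2-enoate (E/Z mixture) | CCOC(=O)C(OCc1ccccc1)=C(Cl)c1cc(OC)c(OCc2ccccc2)cc1OCc1ccccc1
F2 | step 14 | 2-(benzyloxy)-1-[6-(benzyloxy)-3,4-dimethoxy-2-(methoxymethoxy)phenyl]ethan-1-one | O=C(COCc1ccccc1)c1c(OCOC)c(OC)c(OC)cc1OCc1ccccc1
F3 | step 14 | 2-(benzyloxy)-1-[6-(benzyloxy)-2-hydroxy-3,4-dimethoxyphenyl]ethan-1-one | O=C(COCc1ccccc1)c1c(O)c(OC)c(OC)cc1OCc1ccccc1
F4 | step 14 | 2,4-bis(benzyloxy)-5-methoxybenzoic acid | COc1cc(C(=O)O)c(OCc2ccccc2)cc1OCc1ccccc1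
F5 | step 14 | 3-(benzyloxy)-2-[(benzyloxy)acetyl]-5,6-dimethoxyphenyl 2,4-bis(benzyloxy)-5-methoxybenzoate | COc1cc(C(=O)Oc2c(OC)c(OC)cc(OCc3ccccc3)c2C(=O)COCc2ccccc2)c(OCc2ccccc2)cc1OCc1ccccc1
F6 | step 14 | 2-(benzyloxy)-1-[6-(benzyloxy)-2-hydroxy-3,4-dimethoxyphenyl]-3-[2,4-bis(benzyloxy)-5-methoxyphenyl]propane-1,3-dione | COc1cc(C(=O)C(OCc2ccccc2)C(=O)c2c(O)c(OC)c(OC)cc2OCc2ccccc2)c(OCc2ccccc2)cc1OCc1ccccc1
F0 | step 15 | none | none
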